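**Retrosynthetic overview**
1. Last disconnection: the exocyclic C-7=C-8 bond. Aldol addition at C-8 of a 2-chloro-4-silyloxy-4-octenylcyclopent-2-enone to methyl (Z)-7-oxohept-5-enoate, then E1cB dehydration and desilylation.
2. Key disconnection: the ring bonds C-11–C-12 and C-9–C-10 together, back to the acyclic ketone ClC≡C–CO–CH2–CH(OSiEt3)–CH2–CH=CH–C5H11. Monovalent gold makes a β-acyl-β-chloro vinylidene (C-9 now on the chlorine-bearing C-10), whose carbene carbon C-11 inserts into the C-12–H bond with retention.
3. Enabling feature: in the cyclopentenone ring (C-8 to C-12) the triad C-9(=O)–C-10(Cl)=C-11(H) is the retron of a chloroalkynyl ketone. The oxygen-bearing quaternary C-12 lies 1,5 to C-11 (through C-10, C-9, C-8), so it can be carried as a secondary carbinol C–H of fixed configuration.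
4. The carbinol comes from the chiral pool: ethyl (R)-4-chloro-3-hydroxybutanoate → epoxy ester → BF3-promoted opening by a (Z)-heptenylcopper reagent (pentyl Grignard, CuBr, acetylene) → silyl ether → Weinreb amide → chloroethynyl ketone.
5. Ring order: there is one ring only, the cyclopentenone, closed in the key step. The enal comes from a Z-selective Wittig reaction in three steps.

Key step: step 6

Assumption: a chloroalkynyl ketone is taken to enter the gold vinylidene manifold as bromoalkynyl ketones do, if necessary at somewhat higher temperature; locants in the text follow prostanoid numbering (ester carbon C-1, ring C-8 to C-12, chlorine on C-10).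

**Step 1**
Reactants: 1 ethyl (3R)-4-chloro-3-hydroxybutanoate
Product: 2 ethyl [(2R)-oxiran-2-yl]acetate
Conditions: Ag2O, DME, 60 °C, dark
Reagents that add atoms: none
Why: silver-assisted intramolecular Williamson etherification (halohydrin to epoxide) under non-basic conditions should avoid E1cB opening to the 4-hydroxybut-2-enoate, and the carbinol centre is not involved, so the chiral-pool configuration is kept.

**Step 2**
Reactants: 2 ethyl [(2R)-oxiran-2-yl]acetate; 3 n-pentylmagnesium bromide; 4 acetylene
Product: 7 ethyl (3S,5Z)-3-hydroxyundec-5-enoate, via pentylcopper 5 (not isolated), via alkenylcopper 6 (not isolated)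
Conditions: 3, CuBr·SMe2, Et2O/Me2S, −45 °C; 4, −25 °C; then 2, BF3·OEt2, −78 °C; aq NH4Cl
Reagents that add atoms: none
Why: Normant syn-carbocupration of acetylene by pentylcopper fixes the cis geometry of the later C-14=C-15 bond, and the BF3-promoted SN2 opening at the epoxide CH2 by the alkenylcopper reagent (organocopper opening of β,γ-epoxy esters is a known route to β-hydroxy esters) does not touch the carbinol centre.

**Step 3**
Reactants: 7 ethyl (3S,5Z)-3-hydroxyundec-5-enoate
Product: 8 ethyl (3S,5Z)-3-[(triethylsilyl)oxy]undec-5-enoate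
Conditions: Et3SiCl, imidazole, CH2Cl2, 0 °C to rt
Reagents that add atoms: chlorotriethylsilane, CC[Si](Cl)(CC)CC
Why: standard imidazole-promoted silylation of a secondary alcohol; the triethylsilyl ether prevents cyclisation of the later β-oxygenated ynone to a dihydropyranone and is the only protecting group of the route.

**Step 4**
Reactants: 8 ethyl (3S,5Z)-3-[(triethylsilyl)oxy]undec-5-enoate
Product: 9 (3S,5Z)-N-methoxy-N-methyl-3-[(triethylsilyl)oxy]undec-5-enamide
Conditions: MeNHOMe·HCl, iPrMgCl, THF, −20 to 0 °C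
Reagents that add atoms: N,O-dimethylhydroxylamine hydrochloride, CNOC.Cl
Why: aminolysis of the ester by the magnesium amide (Weinreb amide formation) is fast at low temperature and the reagent is too weakly basic to eliminate the β-silyloxy group.

**Step 5**
Reactants: 9 (3S,5Z)-N-methoxy-N-methyl-3-[(triethylsilyl)oxy]undec-5-enamide; 10 (Z)-1,2-dichloroethene
Product: 12 (5S,7Z)-1-chloro-5-[(triethylsilyl)oxy]tridec-7-en-1-yn-3-one, via chloroethynyllithium 11 (not isolated)
Conditions: 10, MeLi (2 equiv per 10), Et2O, 0 °C; then 9, THF, −78 to −30 °C; inverse quench into cold aq NH4Cl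
Reagents that add atoms: none
Why: chloroethynyllithium, made from 1,2-dichloroethene by elimination and metalation with MeLi, should add once to the Weinreb amide because the chelated tetrahedral adduct survives until the quench, and the inverse quench keeps the freed amine from adding to the ynone.

**Step 6**
Reactants: 12 (5S,7Z)-1-chloro-5-[(triethylsilyl)oxy]tridec-7-en-1-yn-3-one
Product: 14 (4S)-2-chloro-4-[(2Z)-oct-2-en-1-yl]-4-[(triethylsilyl)oxy]cyclopent-2-en-1-one, via gold vinylidene 13 (not isolated)
Conditions: (BrettPhos)AuNTf2 (5 mol %; BrettPhos = 2-(dicyclohexylphosphino)-3,6-dimethoxy-2',4',6'-triisopropylbiphenyl), 4 Å MS, ClCH2CH2Cl, 60 °C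
Reagents that add atoms: none
Why: Proposed new method: the cationic monovalent gold complex binds the chloroalkyne of 12 and a 1,2-shift across the triple bond gives the β-acyl-β-chloro gold vinylidene 13; written as acyl migration (known for acyl alkynes on ruthenium and in the thermal interconversion of alkynones and alkylidene carbenes), it joins the carbonyl carbon C-9 to the chlorine-bearing carbon C-10 and leaves the former carbonyl-bound carbon as the electrophilic carbene carbon C-11, and the degenerate chloride shift known for bromo- and iodoalkynes on gold leads to the same 13. C-11 then inserts into the C-12–H bond, which lies 1,5 to it, and the gold fragment is released. The closest known reaction types are the gold-catalysed cyclisation of bromoalkynyl ketones to 2-bromocyclopent-2-enones through gold vinylidenes and the thermal α-alkynone cyclisation; a chloroalkyne and an oxygen-bearing methine that becomes a quaternary stereocentre go beyond them. The ring (C-8 to C-12) closes by formal carbene 1,5 C–H insertion through a five-membered transition state, in which hydrogen passes from C-12 to C-11 as the C-11–C-12 bond forms. The C-12 stereocentre is controlled by the carbinol centre already present in 12, because such insertions go with retention, so (S)-12 should give (S)-14. The step needs site selectivity (1,5 C–H over the allylic 1,6 C–H bonds, the cis alkene and the silyl ether oxygen) and a concerted insertion without a free oxocarbenium ion; the five-membered transition state, the hydridic tertiary C–H bond next to oxygen, the bulky biaryl phosphine and the weakly coordinating triflimide should secure both.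

**Step 7**
Reactants: 15 (4-carboxybutyl)triphenylphosphonium bromide; 16 (tert-butyldimethylsilyloxy)acetaldehyde
Product: 18 (5Z)-7-[(tert-butyldimethylsilyl)oxy]hept-5-enoic acid, via phosphorus ylide 17 (not isolated)
Conditions: NaN(SiMe3)2 (2 equiv), THF, 0 °C; then 16, −78 °C to rt; dilute HCl to pH 4
Reagents that add atoms: none
Why: Wittig olefination with a non-stabilised ylide under lithium-free conditions at low temperature is Z-selective and sets the later C-5=C-6 cis bond.

**Step 8**
Reactants: 18 (5Z)-7-[(tert-butyldimethylsilyl)oxy]hept-5-enoic acid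
Product: 19 methyl (5Z)-7-hydroxyhept-5-enoate
Conditions: HCl (1.25 M in MeOH), 0 °C to rt
Reagents that add atoms: methanol, CO
Why: HCl in methanol should bring about Fischer esterification of the acid and methanolysis of the primary silyl ether in one pot without touching the isolated cis alkene.

**Step 9**
Reactants: 19 methyl (5Z)-7-hydroxyhept-5-enoate
Product: 20 methyl (5Z)-7-oxohept-5-enoate
Conditions: Dess–Martin periodinane, NaHCO3, CH2Cl2, 0 °C; used at once
Reagents that add atoms: none
Why: buffered Dess–Martin oxidation of the allylic alcohol is neutral and fast at 0 °C, so the cis enal should form without isomerisation if it is used directly.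

**Step 10**
Reactants: 14 (4S)-2-chloro-4-[(2Z)-oct-2-en-1-yl]-4-[(triethylsilyl)oxy]cyclopent-2-en-1-one; 20 methyl (5Z)-7-oxohept-5-enoate
Product: 22 methyl (5Z)-7-[(2S)-4-chloro-2-[(2Z)-oct-2-en-1-yl]-5-oxo-2-[(triethylsilyl)oxy]cyclopent-3-en-1-yl]-7-hydroxyhept-5-enoate (mixture of diastereomers at the two new centres), via lithium dienolate 21 (not isolated)
Conditions: LiN(SiMe3)2, THF, −78 °C; then 20, −78 °C; AcOH, −78 °C
Reagents that add atoms: none
Why: deprotonation of 14 can only occur at C-8 (C-10 carries chlorine, C-12 is quaternary), and the lithium dienolate should add 1,2 to the enal at −78 °C in a directed aldol addition; the two new centres are removed in the next step, so their configuration does not matter.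

**Step 11**
Reactants: 22 methyl (5Z)-7-[(2S)-4-chloro-2-[(2Z)-oct-2-en-1-yl]-5-oxo-2-[(triethylsilyl)oxy]cyclopent-3-en-1-yl]-7-hydroxyhept-5-enoate
Product: 24 methyl (5Z,7E)-7-[(2R)-4-chloro-2-[(2Z)-oct-2-en-1-yl]-5-oxo-2-[(triethylsilyl)oxy]cyclopent-3-en-1-ylidene]hept-5-enoate, via allylic mesylate 23 (not isolated)
Conditions: MsCl, Et3N, CH2Cl2, −20 °C; then DBU, 0 °C
Reagents that add atoms: none
Why: mesylation and E1cB elimination through the C-8 enolate give the cross-conjugated dienone, and this elimination should favour the 7E isomer (chain anti to the C-9 carbonyl), with any 7Z isomer to be removed by chromatography.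

**Step 12**
Reactants: 24 methyl (5Z,7E)-7-[(2R)-4-chloro-2-[(2Z)-oct-2-en-1-yl]-5-oxo-2-[(triethylsilyl)oxy]cyclopent-3-en-1-ylidene]hept-5-enoate
Product: 25 methyl (5Z,7E,12R,14Z)-10-chloro-12-hydroxy-9-oxoprosta-5,7,10,14-tetraen-1-oate (target)
Conditions: HF·pyridine, pyridine, THF, 0 °C
Reagents that add atoms: none
Why: buffered fluoride cleavage of the tertiary triethylsilyl ether is mild enough for the cross-conjugated dienone, the tertiary allylic alcohol and the methyl ester.

**Compound list**
1 | ethyl (3R)-4-chloro-3-hydroxybutanoate | CCOC(=O)C[C@@H](O)CCl | starting material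
2 | ethyl [(2R)-oxiran-2-yl]acetate | CCOC(=O)C[C@@H]1CO1 | intermediate
3 | n-pentylmagnesium bromide (n-C5H11MgBr) | CCCCC[Mg]Br | starting material
4 | acetylene | C#C | starting material
5 | pentylcopper–magnesium bromide complex (n-C5H11Cu·MgBr2) | CCCCC[Cu].Br[Mg]Br | intermediate (not isolated)
6 | (Z)-hept-1-en-1-ylcopper–magnesium bromide complex | CCCCC/C=C\[Cu].Br[Mg]Br | intermediate (not isolated)
7 | ethyl (3S,5Z)-3-hydroxyundec-5-enoate | CCCCC/C=C\C[C@H](O)CC(=O)OCC | intermediate
8 | ethyl (3S,5Z)-3-[(triethylsilyl)oxy]undec-5-enoate | CCCCC/C=C\C[C@H](O[Si](CC)(CC)CC)CC(=O)OCC | intermediate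
9 | (3S,5Z)-N-methoxy-N-methyl-3-[(triethylsilyl)oxy]undec-5-enamide | CCCCC/C=C\C[C@H](O[Si](CC)(CC)CC)CC(=O)N(C)OC | intermediate
10 | (Z)-1,2-dichloroethene | Cl/C=C\Cl | starting material
11 | chloroethynyllithium (LiC≡CCl) | [Li]C#CCl | intermediate (not isolated)
12 | (5S,7Z)-1-chloro-5-[(triethylsilyl)oxy]tridec-7-en-1-yn-3-one | CCCCC/C=C\C[C@H](O[Si](CC)(CC)CC)CC(=O)C#CCl | intermediate
13 | (BrettPhos)gold vinylidene of 12, triflimide salt: the vinylidene carbon carries gold, its neighbour carries chlorine and the acyl group | CCCCC/C=C\C[C@H](O[Si](CC)(CC)CC)CC(=O)C(Cl)=C=[Au][P+](C1CCCCC1)(C1CCCCC1)c1c(OC)ccc(OC)c1-c1c(C(C)C)cc(C(C)C)cc1C(C)C.FC(F)(F)S(=O)(=O)[N-]S(=O)(=O)C(F)(F)F | intermediate (not isolated)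
14 | (4S)-2-chloro-4-[(2Z)-oct-2-en-1-yl]-4-[(triethylsilyl)oxy]cyclopent-2-en-1-one | CCCCC/C=C\C[C@@]1(O[Si](CC)(CC)CC)C=C(Cl)C(=O)C1 | intermediate
15 | (4-carboxybutyl)triphenylphosphonium bromide | OC(=O)CCCC[P+](c1ccccc1)(c1ccccc1)c1ccccc1.[Br-] | starting material
16 | (tert-butyldimethylsilyloxy)acetaldehyde | CC(C)(C)[Si](C)(C)OCC=O | starting material
17 | sodium 5-(triphenyl-λ5-phosphanylidene)pentanoate | [Na+].[O-]C(=O)CCCC=P(c1ccccc1)(c1ccccc1)c1ccccc1 | intermediate (not isolated)
18 | (5Z)-7-[(tert-butyldimethylsilyl)oxy]hept-5-enoic acid | OC(=O)CCC/C=C\CO[Si](C)(C)C(C)(C)C | intermediate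
19 | methyl (5Z)-7-hydroxyhept-5-enoate | COC(=O)CCC/C=C\CO | intermediate
20 | methyl (5Z)-7-oxohept-5-enoate | COC(=O)CCC/C=C\C=O | intermediate
21 | lithium (3S)-5-chloro-3-[(2Z)-oct-2-en-1-yl]-3-[(triethylsilyl)oxy]cyclopenta-1,4-dien-1-olate | CCCCC/C=C\C[C@@]1(O[Si](CC)(CC)CC)C=C(Cl)C(O[Li])=C1 | intermediate (not isolated)
22 | methyl (5Z)-7-[(2S)-4-chloro-2-[(2Z)-oct-2-en-1-yl]-5-oxo-2-[(triethylsilyl)oxy]cyclopent-3-en-1-yl]-7-hydroxyhept-5-enoate, mixture of diastereomers at the ring CH and the carbinol CH | CCCCC/C=C\C[C@@]1(O[Si](CC)(CC)CC)C=C(Cl)C(=O)C1C(O)/C=C\CCCC(=O)OC | intermediate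
23 | methanesulfonate of 22 | CCCCC/C=C\C[C@@]1(O[Si](CC)(CC)CC)C=C(Cl)C(=O)C1C(OS(C)(=O)=O)/C=C\CCCC(=O)OC | intermediate (not isolated)
24 | methyl (5Z,7E)-7-[(2R)-4-chloro-2-[(2Z)-oct-2-en-1-yl]-5-oxo-2-[(triethylsilyl)oxy]cyclopent-3-en-1-ylidene]hept-5-enoate | CCCCC/C=C\C[C@@]1(O[Si](CC)(CC)CC)C=C(Cl)C(=O)/C1=C/C=C\CCCC(=O)OC | intermediate
25 | methyl (5Z,7E,12R,14Z)-10-chloro-12-hydroxy-9-oxoprosta-5,7,10,14-tetraen-1-oate | CCCCC/C=C\C[C@@]1(O)C=C(Cl)C(=O)/C1=C/C=C\CCCC(=O)OC | target

**Totals**
Total step count: 12.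
Longest linear sequence: 9 steps (steps 1 to 6 and 10 to 12).

**Steps most likely to fail**

Step 6 (proposed new method). The chloroalkyne may fail to isomerise to the vinylidene, because the 1,2-shift is easier for bromine. Water, the silyl ether oxygen or the alkene would then attack the gold-bound alkyne, or hydride transfer would occur without ring closure. The fallback uses the known bromoalkyne version and puts chlorine in afterwards; it sets out from 9 and comes back at 14. Ethynylmagnesium bromide (HC≡CMgBr, THF, −20 °C) adds to 9 to give the terminal ynone (5S,7Z)-5-[(triethylsilyl)oxy]tridec-7-en-1-yn-3-one F1. NBS with catalytic AgNO3 in acetone gives the bromoalkynyl ketone (5S,7Z)-1-bromo-5-[(triethylsilyl)oxy]tridec-7-en-1-yn-3-one F2. (BrettPhos)AuNTf2 in 1,2-dichloroethane gives the bromo enone (4S)-2-bromo-4-[(2Z)-oct-2-en-1-yl]-4-[(triethylsilyl)oxy]cyclopent-2-en-1-one F3. Pd(PPh3)4 and hexamethylditin (Me3SnSnMe3, toluene, 80 °C) give the stannyl enone (4S)-4-[(2Z)-oct-2-en-1-yl]-4-[(triethylsilyl)oxy]-2-(trimethylstannyl)cyclopent-2-en-1-one F4. CuCl2 in THF exchanges tin for chlorine and gives 14.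

Step 10. The lithium dienolate may lose the silyloxy group by β-elimination, and the cis enal may isomerise to the trans enal or condense with itself under the basic conditions before the C–C bond forms. The fallback uses a neutral nucleophile under Lewis acid activation; it sets out from 14 and comes back at 22. Me3SiOSO2CF3 and Et3N (CH2Cl2, −78 °C) convert 14 into the silyl dienol ether {[(3S)-5-chloro-3-[(2Z)-oct-2-en-1-yl]-3-[(triethylsilyl)oxy]cyclopenta-1,4-dien-1-yl]oxy}trimethylsilane F5. Mukaiyama aldol addition of F5 to 20 with BF3·OEt2 at −78 °C gives 22.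

Step 5. Chloroethynyllithium may decompose before it adds, and the liberated N,O-dimethylhydroxylamine may add to the chloroalkynyl ketone during work-up. The fallback introduces chlorine on a preformed, less electrophilic silyl ynone; it sets out from 9 and comes back at 12. Lithium (trimethylsilyl)acetylide (Me3SiC≡CLi, from ethynyltrimethylsilane and n-BuLi, THF, −78 °C) adds to 9 to give the silyl ynone (5S,7Z)-5-[(triethylsilyl)oxy]-1-(trimethylsilyl)tridec-7-en-1-yn-3-one F6. Silver-catalysed chlorodesilylation with NCS and AgNO3 in acetone gives 12.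

**Further compounds**
F1 | step 6 | (5S,7Z)-5-[(triethylsilyl)oxy]tridec-7-en-1-yn-3-one | CCCCC/C=C\C[C@H](O[Si](CC)(CC)CC)CC(=O)C#C
F2 | step 6 | (5S,7Z)-1-bromo-5-[(triethylsilyl)oxy]tridec-7-en-1-yn-3-one | CCCCC/C=C\C[C@H](O[Si](CC)(CC)CC)CC(=O)C#CBr
F3 | step 6 | (4S)-2-bromo-4-[(2Z)-oct-2-en-1-yl]-4-[(triethylsilyl)oxy]cyclopent-2-en-1-one | CCCCC/C=C\C[C@@]1(O[Si](CC)(CC)CC)C=C(Br)C(=O)C1
F4 | step 6 | (4S)-4-[(2Z)-oct-2-en-1-yl]-4-[(triethylsilyl)oxy]-2-(trimethylstannyl)cyclopent-2-en-1-one | CCCCC/C=C\C[C@@]1(O[Si](CC)(CC)CC)C=C([Sn](C)(C)C)C(=O)C1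
F5 | step 10 | {[(3S)-5-chloro-3-[(2Z)-oct-2-en-1-yl]-3-[(triethylsilyl)oxy]cyclopenta-1,4-dien-1-yl]oxy}trimethylsilane | CCCCC/C=C\C[C@@]1(O[Si](CC)(CC)CC)C=C(Cl)C(O[Si](C)(C)C)=C1
F6 | step 5 | (5S,7Z)-5-[(triethylsilyl)oxy]-1-(trimethylsilyl)tridec-7-en-1-yn-3-one | CCCCC/C=C\C[C@H](O[Si](CC)(CC)CC)CC(=O)C#C[Si](C)(C)C
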